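The route rests on cutting the aryl ether bond O1–C8a of the pyran ring (chroman numbering; arene = ring A, pyran = ring B). C8a sits ortho to C4, so at the C4 ketone level it is the β-carbon of a vinylogous acyl fluoride. In one operation the lithium enolate of 2',4',6'-trifluoroacetophenone adds to acetone (C2–C3), and the resulting tertiary alkoxide closes ring B by displacing either of two equivalent ortho fluorines. The precursor is thus an open-chain aldolate on a symmetric trifluoroarene. The surviving fluorines at C5 and C7 then steer lithiation to C6 (methyl) and C8 (acyl) and finally become the two phenols.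

Key step: step 1

Remark: the single stereocentre is C4 and reads (4R) in chroman numbering. Compound 9 is taken as a purchasable amide.

Step 1
Reactants: 1 2',4',6'-trifluoroacetophenone; 2 acetone
Product: 5 5,7-difluoro-2,2-dimethylchroman-4-one, via lithium enolate 3 (not isolated), via lithium aldolate 4 (not isolated)
Conditions: LiN(iPr)2 (1.05 equiv), THF, −78 °C; 2 (1.5 equiv), −78 °C; warm to 25 °C
Reagents that add atoms: none
Why: LiN(iPr)2 turns 1 into enolate 3, which adds to acetone (lithium aldol addition, C2–C3) to give the tertiary alkoxide 4; on warming, O1 attacks C8a, the β-carbon of the C8a=C4a–C4=O vinylogous acyl fluoride of ring A, the Meisenheimer charge is taken up by the C4 carbonyl and the two meta fluorines, and loss of LiF restores the arene (SNAr addition–elimination). The closest known reaction types are the aldol addition of aryl methyl ketone enolates to acetone and the base-induced cyclisation of 3-hydroxy-1-(2-fluoroaryl)alkan-1-ones to chroman-4-ones, merged here into a formal [4+2] annulation in which acetone supplies O1, C2 and both methyl groups. Ring B closes in the 6-endo-trig conjugate-addition mode, and the quaternary C2 is built without any substitution at a tertiary carbon. No stereocentre is formed. The step needs site selectivity among three C–F bonds: the two ortho ones are equivalent by rotation about the C4–C4a bond, so either closure gives 5, and the para one cannot be reached by the short tether. It also needs closure to beat retro-aldol cleavage, which the substrate secures because the retro-aldol is reversible while fluoride loss as LiF is not, so the equilibrium drains into 5.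

Step 2
Reactants: 5 5,7-difluoro-2,2-dimethylchroman-4-one
Product: 6 (4R)-5,7-difluoro-2,2-dimethylchroman-4-ol
Conditions: RuCl[(R,R)-TsDPEN](p-cymene) (1 mol %), HCO2H/Et3N (5:2), 30 °C
Reagents that add atoms: none
Why: In this Noyori-type asymmetric transfer hydrogenation the (R,R)-TsDPEN ruthenium hydride binds the aryl ketone in the CH/π-stabilised six-membered transition state and delivers hydride to the Si face of C4=O, the sense established for chroman-4-ones and 1-tetralone, which sets (4R).

Step 3
Reactants: 6 (4R)-5,7-difluoro-2,2-dimethylchroman-4-ol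
Product: 8 (4R)-5,7-difluoro-2,2,6-trimethylchroman-4-ol, via C6-lithiated alkoxide 7 (not isolated)
Conditions: n-BuLi (2.1 equiv), THF, −78 °C; MeI (1.05 equiv), −78 °C; H2O
Reagents that add atoms: iodomethane, CI
Why: After alkoxide formation, directed ortho-metalation takes C6–H, which lies between two C–F bonds and is more acidic than C8–H with its single fluorine neighbour, and at −78 °C the aryllithium takes up MeI far faster than the hindered lithium alkoxide, leaving C4 untouched.

Step 4
Reactants: 8 (4R)-5,7-difluoro-2,2,6-trimethylchroman-4-ol; 9 N-methoxy-N-methyl-3-phenylpropanamide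
Product: 12 1-[(4R)-5,7-difluoro-4-hydroxy-2,2,6-trimethylchroman-8-yl]-3-phenylpropan-1-one, via C8-lithiated alkoxide 10 (not isolated), via tetrahedral adduct 11 (not isolated)
Conditions: s-BuLi (2.2 equiv), TMEDA, THF, −78 °C; 9 (1.3 equiv), −78 to −50 °C; H2O
Reagents that add atoms: none
Why: C8–H is the only hydrogen left on ring A and is activated by C7–F and O1 (directed ortho-metalation), and the aryllithium adds only once because the chelated adduct 11 survives until the quench (Weinreb ketone synthesis).

Step 5
Reactants: 12 1-[(4R)-5,7-difluoro-4-hydroxy-2,2,6-trimethylchroman-8-yl]-3-phenylpropan-1-one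
Product: 14 1-[(4R)-5,7-bis(benzyloxy)-4-hydroxy-2,2,6-trimethylchroman-8-yl]-3-phenylpropan-1-one, via 5-benzyloxy-7-fluoro ketone 13 (not isolated)
Conditions: BnOH (5 equiv), KOtBu (4.5 equiv), DMSO/THF, 25 to 60 °C, Ar
Reagents that add atoms: benzyl alcohol, OCc1ccccc1
Why: C5–F is para and C7–F ortho to the C8 carbonyl while O1 and the alkyl groups are no leaving groups, so two successive SNAr addition–elimination events with potassium benzyl oxide (para first in the dissociating solvent, then the inductively activated ortho position) should install both ethers, the excess alcohol keeps the ketone largely un-enolised, and the C4 alkoxide could reach a C–F bond only through a four-membered ring.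

Step 6
Reactants: 14 1-[(4R)-5,7-bis(benzyloxy)-4-hydroxy-2,2,6-trimethylchroman-8-yl]-3-phenylpropan-1-one
Product: 15 1-[(4R)-4,5,7-trihydroxy-2,2,6-trimethylchroman-8-yl]-3-phenylpropan-1-one (target)
Conditions: H2 (1 atm), Pd/C (10 wt %), EtOAc, 25 °C
Reagents that add atoms: none
Why: Catalytic hydrogenolysis of the two primary benzyl aryl ethers under neutral conditions should be much faster than cleavage of the hindered secondary C4–O bond or reduction of the hydrogen-bonded aryl ketone, so both phenols are freed with (4R) retained.

Compound list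
1 | 2',4',6'-trifluoroacetophenone | CC(=O)c1c(F)cc(F)cc1F | starting material
2 | acetone | CC(C)=O | starting material
3 | lithium 1-(2,4,6-trifluorophenyl)ethen-1-olate | C=C([O-])c1c(F)cc(F)cc1F.[Li+] | intermediate
4 | lithium 2-methyl-4-oxo-4-(2,4,6-trifluorophenyl)butan-2-olate | CC(C)([O-])CC(=O)c1c(F)cc(F)cc1F.[Li+] | intermediate
5 | 5,7-difluoro-2,2-dimethylchroman-4-one | CC1(C)CC(=O)c2c(F)cc(F)cc2O1 | intermediate
6 | (4R)-5,7-difluoro-2,2-dimethylchroman-4-ol | Fc1cc2c(c(F)c1)[C@H](O)CC(C)(C)O2 | intermediate
7 | lithium (4R)-5,7-difluoro-6-lithio-2,2-dimethylchroman-4-olate | [Li]c1c(F)cc2c(c1F)[C@H](O[Li])CC(C)(C)O2 | intermediate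
8 | (4R)-5,7-difluoro-2,2,6-trimethylchroman-4-ol | Cc1c(F)cc2c(c1F)[C@H](O)CC(C)(C)O2 | intermediate
9 | N-methoxy-N-methyl-3-phenylpropanamide | CON(C)C(=O)CCc1ccccc1 | starting material
10 | lithium (4R)-5,7-difluoro-8-lithio-2,2,6-trimethylchroman-4-olate | Cc1c(F)c([Li])c2c(c1F)[C@H](O[Li])CC(C)(C)O2 | intermediate
11 | dilithium alkoxide of (4R)-5,7-difluoro-8-[1-hydroxy-1-(N-methoxy-N-methylamino)-3-phenylpropyl]-2,2,6-trimethylchroman-4-ol (hemiaminal carbon unassigned) | Cc1c(F)c(C(O[Li])(CCc3ccccc3)N(C)OC)c2c(c1F)[C@H](O[Li])CC(C)(C)O2 | intermediate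
12 | 1-[(4R)-5,7-difluoro-4-hydroxy-2,2,6-trimethylchroman-8-yl]-3-phenylpropan-1-one | Cc1c(F)c(C(=O)CCc2ccccc2)c2c(c1F)[C@H](O)CC(C)(C)O2 | intermediate
13 | 1-[(4R)-5-(benzyloxy)-7-fluoro-4-hydroxy-2,2,6-trimethylchroman-8-yl]-3-phenylpropan-1-one | Cc1c(F)c(C(=O)CCc2ccccc2)c2c(c1OCc3ccccc3)[C@H](O)CC(C)(C)O2 | intermediate
14 | 1-[(4R)-5,7-bis(benzyloxy)-4-hydroxy-2,2,6-trimethylchroman-8-yl]-3-phenylpropan-1-one | Cc1c(OCc3ccccc3)c(C(=O)CCc2ccccc2)c2c(c1OCc4ccccc4)[C@H](O)CC(C)(C)O2 | intermediate
15 | 1-[(4R)-4,5,7-trihydroxy-2,2,6-trimethylchroman-8-yl]-3-phenylpropan-1-one | Cc1c(O)c(C(=O)CCc2ccccc2)c2c(c1O)[C@H](O)CC(C)(C)O2 | target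

Total step count: 6. Longest linear sequence: 6.

Steps most likely to fail

Step 5. Three processes threaten this step.
- The exchange may stall after the first fluorine, once ring A is richer and the C8 carbonyl is pushed out of conjugation.
- The ketone may rest as its enolate.
- Alkoxide-mediated hydride shuttling between the C4 alkoxide and carbonyl groups may erode the C4 configuration.

The fallback sets out from 12 and moves the activating role to C4. Dess–Martin oxidation of the C4 carbinol gives 5,7-difluoro-2,2,6-trimethyl-8-(3-phenylpropanoyl)chroman-4-one F1. Its ring-held, coplanar C4 carbonyl lies ortho to C5–F and para to C7–F. BnOH and K2CO3 in DMF at ambient temperature should then give 5,7-bis(benzyloxy)-2,2,6-trimethyl-8-(3-phenylpropanoyl)chroman-4-one F2, with no stereocentre at risk. Asymmetric transfer hydrogenation with RuCl[(R,R)-TsDPEN](p-cymene) and HCO2H/Et3N should reduce only the C4 ketone, because the C8 ketone, flanked by O1 and the C7 benzyloxy group, is twisted and shielded. This re-sets (4R) and comes back to the route at 14.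

Step 1. Retro-aldol cleavage on warming may outrun ring closure and open the way to intermolecular arylation or self-condensation of the enolate. The fallback sets out from 1. TMSOTf and Et3N give trimethyl{[1-(2,4,6-trifluorophenyl)ethenyl]oxy}silane F3. Mukaiyama aldol addition to acetone 2 with TiCl4 in CH2Cl2 at −78 °C gives, after work-up, the neutral and isolable 3-hydroxy-3-methyl-1-(2,4,6-trifluorophenyl)butan-1-one F4. K2CO3 in DMF at ambient temperature then closes the same O1–C8a bond by SNAr and comes back to the route at 5.

Step 6. Hydrogenolysis or ionisation of the electron-rich benzylic C4–O bond may set in as soon as the flanking phenols are free. The fallback sets out from 12 and changes the protecting group and its mode of removal. Allyl alcohol and NaH in DMF give 1-[(4R)-4-hydroxy-2,2,6-trimethyl-5,7-bis(prop-2-enyloxy)chroman-8-yl]-3-phenylpropan-1-one F5. Tsuji–Trost deallylation with Pd(PPh3)4 and morpholine in THF at ambient temperature frees both phenols under neutral, non-reducing conditions and comes back to the route at 15.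

Further compounds
F1 | step 5 | 5,7-difluoro-2,2,6-trimethyl-8-(3-phenylpropanoyl)chroman-4-one | Cc1c(F)c(C(=O)CCc2ccccc2)c2c(c1F)C(=O)CC(C)(C)O2
F2 | step 5 | 5,7-bis(benzyloxy)-2,2,6-trimethyl-8-(3-phenylpropanoyl)chroman-4-one | Cc1c(OCc3ccccc3)c(C(=O)CCc2ccccc2)c2c(c1OCc4ccccc4)C(=O)CC(C)(C)O2
F3 | step 1 | trimethyl{[1-(2,4,6-trifluorophenyl)ethenyl]oxy}silane | C=C(O[Si](C)(C)C)c1c(F)cc(F)cc1F
F4 | step 1 | 3-hydroxy-3-methyl-1-(2,4,6-trifluorophenyl)butan-1-one | CC(C)(O)CC(=O)c1c(F)cc(F)cc1F
F5 | step 6 | 1-[(4R)-4-hydroxy-2,2,6-trimethyl-5,7-bis(prop-2-enyloxy)chroman-8-yl]-3-phenylpropan-1-one | Cc1c(OCC=C)c(C(=O)CCc2ccccc2)c2c(c1OCC=C)[C@H](O)CC(C)(C)O2
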